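The runs come from a simulation for an exercise; the scatter is artificial.

If starting material leaves this flask by two roads, to target and to homo dimer, ask one thing first: what does each lost percent of it give?

| flask | starting material | reagent | second substrate | free catalyst | remark | time |
|---|---|---|---|---|---|---|
| larch | 0.10 M | 1.1 equiv | 0.20 equiv | 0.5 mol% | the very flask that is asked about, followed so far |  |
| flask | 0.10 M | 1.10 equiv | 0.200 equiv | 0.5 mol% |  | 50 h |

- larch (time / h: target / %, starting material / %): 1.50: 15.0, 70.6; 3.00: 23.9, 54.3; 5.00: 30.9, 41.6; 6.00: 33.1, 37.3; 8.00: 37.9, 30.1; 10.0: 40.9, 26.5

(standard deviation of a reading: 0.5 percentage points)

- amount of target in percent of the starting material charged, at 2.5 h, 12 h and 50 h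

- percentages count the starting material that a species holds: one homo dimer counts as two
- candidate steps: starting material + reagent + free catalyst -> free catalyst + target; second substrate + reagent + free catalyst -> free catalyst + second product; free catalyst -> spent catalyst; 2 starting material -> homo dimer

Take the readings of the larch run at 5.00 h and 10.0 h. They give 66.2% as the target share (a selectivity), the target gained per starting material lost. Object at once: the last two readings give 83.3%. But that rests on a drop of 3.6 percentage points, with a scatter of 0.5 points on each reading. Keep the wider window.

Now ask how much starting material is left to share. Its half-life reads 7.69 h over the wider window and 10.9 h over the last two readings. Use the later one, though it rests on that same small drop. It gives 43.0% of target at 12 h. For 2.5 h, draw the chord between the readings on either side: 20.9%. The curve bends, so read that as a low estimate.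

At 50 h the same half-life leaves 2.07% of starting material and gives 57.1% of target. Object again: the half-life already reads longer late in the larch run. So double it. That leaves 7.41% and gives 53.5%. Commit to this second figure.

The forecast gives 21.4%, 43.5% and 53%, on the ground that “Both the dimer and the dying catalyst then slow things down”. At 12 h my 43.0% stands below its figure.

The flask gives 21.0%, 42.7% and 54.0%.

    starting material + reagent + free catalyst → free catalyst + target (k = 2600 /M²/h)
    second substrate + reagent + free catalyst → free catalyst + second product (k = 22000 /M²/h)
    free catalyst → spent catalyst (k = 0.0210 /h)
    2 starting material → homo dimer (k = 0.660 /M/h)

In this flask the half-life of starting material by the target step at 3.88 h is 9.1 h, shorter than the 33 h half-life of free catalyst by its loss to spent catalyst alone, and at 50.0 h free catalyst still holds 35.0% of the catalyst while starting material stands at 4.6%. Apply the target share to the drop from 26.5% at 10.0 h to that 4.6%: it gives 55.4% of target, and the flask holds 54.0%.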